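## Retrosynthetic overview

- **Feature:** the only ring is the butyrolactone O1–C2(=O)–C3–C4–C5. Its neighbouring carbons C3 and C4 each carry a 3,4,5-trimethoxybenzyl arm (C7' on C3, C7 on C4). C2–C3–C7' therefore has the carbon pattern of a propiolate, and C5–C4–C7–aryl that of a cinnamyl alcohol.
- **Endgame:** the trans C3 centre is traced back to its cis epimer (base equilibration against the fixed C4). The cis epimer is traced back to the E-arylidene lactone with a C3=C7' double bond (conjugate reduction).
- **Key disconnection:** C7'–aryl and C3–C4 are cut together, which opens the lactone to an acyclic cinnamyl propiolate and frees the second aryl group as its boronic acid. In the forward direction a rhodium/chiral diene arylation–cyclisation cascade forms the one ring (5-exo) and sets C4.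
- **Precursor:** the enyne ester comes from propiolic acid and trimethoxycinnamyl alcohol, and the alcohol from trimethoxycinnamic acid (esterification, 1,2-reduction).

Key step: step 4

No precedent fixes the sense of induction for this substrate class, so the route is written with Ph-bod* defined as the diene enantiomer that leads to R at C4. A trial run shows which of the two equally available enantiomers this is.

## Route

Step 1
Reactants: 1 (E)-3,4,5-trimethoxycinnamic acid
Product: 2 methyl (E)-3-(3,4,5-trimethoxyphenyl)prop-2-enoate
Conditions: MeOH, H2SO4 (cat.), reflux
Reagents that add atoms: methanol, CO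
Why: Fischer esterification in excess methanol drives the acid to its methyl ester, and neither the E-alkene nor the aryl ethers respond to catalytic acid.

Step 2
Reactants: 2 methyl (E)-3-(3,4,5-trimethoxyphenyl)prop-2-enoate
Product: 3 (E)-3-(3,4,5-trimethoxyphenyl)prop-2-en-1-ol
Conditions: (iBu)2AlH (2.4 equiv), CH2Cl2, −78 to 0 °C; aq. potassium sodium tartrate
Reagents that add atoms: none
Why: 1,2-Reduction of an α,β-unsaturated ester with the electrophilic hydride (iBu)2AlH should give the allylic alcohol with the conjugated E-alkene intact, whereas a nucleophilic hydride such as LiAlH4 could partly saturate it.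

Step 3
Reactants: 3 (E)-3-(3,4,5-trimethoxyphenyl)prop-2-en-1-ol; 4 propiolic acid
Product: 5 (E)-3-(3,4,5-trimethoxyphenyl)allyl propiolate
Conditions: DCC (1.1 equiv), DMAP (5 mol%), CH2Cl2, −20 to 0 °C
Reagents that add atoms: none
Why: Steglich esterification (carbodiimide activation with DMAP as acyl-transfer catalyst) acylates the primary allylic alcohol under near-neutral conditions that do not ionise the electron-rich cinnamyl system, and the low temperature and small DMAP charge hold back conjugate addition of DMAP to the ynoate.

Step 4
Reactants: 5 (E)-3-(3,4,5-trimethoxyphenyl)allyl propiolate; 6 (3,4,5-trimethoxyphenyl)boronic acid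
Product: 9 (R,E)-3-(3,4,5-trimethoxybenzylidene)-4-(3,4,5-trimethoxybenzyl)oxolan-2-one, via alkenylrhodium species 7 (not isolated), via benzylrhodium species 8 (not isolated)
Conditions: [RhCl(C2H4)2]2 (2.5 mol%), Ph-bod* [2,5-diphenylbicyclo[2.2.2]octa-2,5-diene] (5.5 mol%, enantiomer chosen for 9), KOH (10 mol%), 6 (2 equiv), 1,4-dioxane/H2O 10:1, 40 °C, slow addition of 5
Reagents that add atoms: none
Why: Proposed new method: the hydroxorhodium–diene complex (monovalent rhodium) made from [RhCl(C2H4)2]2, the diene and KOH takes over the aryl group of 6 by transmetallation and adds it syn across the alkyne of 5, aryl to the terminal carbon C7' and rhodium to C3 next to the carbonyl, to give alkenylrhodium 7; 7 inserts the cinnamyl C4=C7 bond to give benzylrhodium 8, and water cleaves the C7–Rh bond of 8 to release 9 and the hydroxorhodium catalyst. The closest known reaction type is the rhodium/chiral diene catalysed asymmetric arylative cyclisation of 1,6-enynes with arylboronic acids, known for internal alkynes, carbon, ether or sulfonamide tethers and electron-poor alkene acceptors but not for an ester tether, a terminal ynoate or a styrene acceptor; that allyl alkynoates do close to α-alkylidene butyrolactones in palladium- and rhodium-catalysed enyne cyclisations argues that the s-cis ester rotamer can be reached on a metal. The lactone ring closes 5-exo-trig (C3 onto C4), a mode favoured over 6-endo both by ring size and because it places rhodium on benzylic C7, where η3 coordination to the trimethoxyphenyl ring stabilises it. C4, the only new stereocentre, is set in this insertion: the twofold-symmetric chiral diene blocks one quadrant on each side of rhodium, so that only one face of the E-alkene can lie parallel to the Rh–C3 bond, and the diene enantiomer is chosen for R. The E geometry of C3=C7' follows from the syn arylrhodation and the retention at C3 during insertion (aryl cis to C4, H cis to C2=O), and the regiochemistry of arylrhodation follows from the polarisation of the alkyne by the ester. The step needs ring closure to outrun protonolysis or 1,4-rhodium shift of 7, protonolysis of 8 to outrun β-hydride loss from C4, and arylrhodation to outrun alkyne oligomerisation, ester cleavage and ionisation of the cinnamyl C–O bond; the stabilised benzylrhodium, the aqueous medium, the slow addition of 5 into excess 6, and a KOH charge so small that it is held as boronate are what should secure this.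

Step 5
Reactants: 9 (R,E)-3-(3,4,5-trimethoxybenzylidene)-4-(3,4,5-trimethoxybenzyl)oxolan-2-one
Product: 10 (3S,4R)-3,4-bis(3,4,5-trimethoxybenzyl)oxolan-2-one (cis lactone)
Conditions: NaBH4 (4 equiv), NiCl2·6H2O (0.3 equiv), MeOH/THF, 0 °C
Reagents that add atoms: none
Why: Nickel boride conjugate reduction: the boride formed in situ from NiCl2 and NaBH4 saturates the cinnamate-type C3=C7' bond and should leave the lactone carbonyl and aryl ethers alone at 0 °C, with hydrogen reaching C3 mainly from the ring face away from the C4 benzyl group so that the cis (3S) epimer should prevail, while C4 is untouched and any trans epimer formed is already 11 and is carried along.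

Step 6
Reactants: 10 (3S,4R)-3,4-bis(3,4,5-trimethoxybenzyl)oxolan-2-one
Product: 11 (−)-cubebininolide, (3R,4R)-3,4-bis(3,4,5-trimethoxybenzyl)oxolan-2-one (trans lactone)
Conditions: DBU (1 equiv), toluene, 100 °C
Reagents that add atoms: none
Why: Base-mediated epimerisation through the lactone enolate (thermodynamic equilibration): only C3–H is acidic, so DBU deprotonates C3 reversibly without opening the ring, and the mixture should drain to the trans (3R,4R) lactone, in which the two vicinal arylmethyl groups avoid each other, with C4 as the fixed reference centre.

## Compound list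

1 | (E)-3,4,5-trimethoxycinnamic acid | COc1cc(/C=C/C(=O)O)cc(OC)c1OC | starting material
2 | methyl (E)-3-(3,4,5-trimethoxyphenyl)prop-2-enoate | COc1cc(/C=C/C(=O)OC)cc(OC)c1OC | intermediate
3 | (E)-3-(3,4,5-trimethoxyphenyl)prop-2-en-1-ol | COc1cc(/C=C/CO)cc(OC)c1OC | intermediate
4 | propiolic acid | C#CC(=O)O | starting material
5 | (E)-3-(3,4,5-trimethoxyphenyl)allyl propiolate | C#CC(=O)OC/C=C/c1cc(OC)c(OC)c(OC)c1 | intermediate
6 | (3,4,5-trimethoxyphenyl)boronic acid | COc1cc(B(O)O)cc(OC)c1OC | starting material
7 | alkenylrhodium species: rhodium on C3, aryl on C7' cis to rhodium (diene ligand not drawn) | COc1cc(/C=C(\[Rh])C(=O)OC/C=C/c2cc(OC)c(OC)c(OC)c2)cc(OC)c1OC | intermediate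
8 | benzylrhodium species: closed E-arylidene lactone with rhodium on C7, drawn in its σ form (diene ligand not drawn; the C7 configuration is lost on protonolysis) | COc1cc(/C=C2/C(=O)OC[C@@H]2C([Rh])c2cc(OC)c(OC)c(OC)c2)cc(OC)c1OC | intermediate
9 | (R,E)-3-(3,4,5-trimethoxybenzylidene)-4-(3,4,5-trimethoxybenzyl)oxolan-2-one | COc1cc(/C=C2/C(=O)OC[C@@H]2Cc2cc(OC)c(OC)c(OC)c2)cc(OC)c1OC | intermediate
10 | (3S,4R)-3,4-bis(3,4,5-trimethoxybenzyl)oxolan-2-one (cis) | COc1cc(C[C@H]2COC(=O)[C@H]2Cc2cc(OC)c(OC)c(OC)c2)cc(OC)c1OC | intermediate
11 | (−)-cubebininolide, (3R,4R)-3,4-bis(3,4,5-trimethoxybenzyl)oxolan-2-one (trans) | COc1cc(C[C@H]2COC(=O)[C@@H]2Cc2cc(OC)c(OC)c(OC)c2)cc(OC)c1OC | target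

Total step count: 6
Longest linear sequence: 6 steps (1 → 2 → 3 → 5 → 9 → 10 → 11)

## Steps most likely to fail

**First, step 4 (the new cascade).**
- The ester may stay in its s-trans rotamer so long that the alkenylrhodium is protonated, or shifts to the aryl ring, before the ring closes.
- After closure, β-hydride loss from C4 may erase the stereocentre.
- The terminal alkyne may oligomerise on rhodium.
- Face selection in the insertion may be poor.

The fallback uses known chemistry. It sets out from 3 and comes back to the route at 11. Hydrogenation of 3 (H2, Pd/C, EtOAc) gives 3-(3,4,5-trimethoxyphenyl)propan-1-ol F1. Acylation of F1 with glyoxylic acid chloride p-toluenesulfonylhydrazone (PhNMe2, CH2Cl2, 0 °C) gives 3-(3,4,5-trimethoxyphenyl)propyl (E)-2-(2-tosylhydrazinylidene)acetate F2. Et3N converts this in the same flask to 3-(3,4,5-trimethoxyphenyl)propyl diazoacetate F3. Slow addition of F3 to the chiral dirhodium carboxamidate Rh2(MPPIM)4, in the enantiomeric form that gives the R lactone, follows in refluxing CH2Cl2. This brings about enantioselective carbene insertion into the C–H bond at the central methylene of the propyl chain and gives (R)-4-(3,4,5-trimethoxybenzyl)oxolan-2-one F4. Enolisation with LiN(SiMe3)2 (THF, −78 °C) and alkylation with 3,4,5-trimethoxybenzyl bromide, which approaches anti to the C4 substituent, should give trans lactone 11 directly.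

**Second, step 3.** DMAP or the alcohol may add in conjugate fashion to the activated propiolic acid, the acyl group may migrate to the N-acylurea, and the ynoate may polymerise. The fallback masks the alkyne terminus. It sets out from 3 and comes back at 5. Compound 3 is coupled (DCC, DMAP, CH2Cl2, 0 °C) with commercial 3-(trimethylsilyl)propiolic acid, whose silyl group shields the β-carbon from nucleophiles. This gives (E)-3-(3,4,5-trimethoxyphenyl)allyl 3-(trimethylsilyl)propiolate F5. Bu4NF buffered with AcOH (THF, −20 °C) then removes the silyl group without touching the ester and delivers 5.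

**Third, step 5.** Excess borohydride may over-reduce the lactone carbonyl, methanol may open the lactone, or the reduction may stall on the hindered trisubstituted alkene. The fallback removes the hydride reagent altogether. It sets out from 9 and comes back at 10. Heterogeneous catalytic hydrogenation (H2, Pd/C, EtOAc, room temperature) adds hydrogen syn from the face opposite the C4 benzyl group. It should give the cis lactone 10, which then passes entirely through step 6. This fallback makes no compound outside the list (F0).

## Further compounds

F1 | step 4 | 3-(3,4,5-trimethoxyphenyl)propan-1-ol | COc1cc(CCCO)cc(OC)c1OC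
F2 | step 4 | 3-(3,4,5-trimethoxyphenyl)propyl (E)-2-(2-tosylhydrazinylidene)acetate | COc1cc(CCCOC(=O)/C=N/NS(=O)(=O)c2ccc(C)cc2)cc(OC)c1OC
F3 | step 4 | 3-(3,4,5-trimethoxyphenyl)propyl diazoacetate | COc1cc(CCCOC(=O)C=[N+]=[N-])cc(OC)c1OC
F4 | step 4 | (R)-4-(3,4,5-trimethoxybenzyl)oxolan-2-one | COc1cc(C[C@H]2COC(=O)C2)cc(OC)c1OC
F5 | step 3 | (E)-3-(3,4,5-trimethoxyphenyl)allyl 3-(trimethylsilyl)propiolate | C[Si](C)(C)C#CC(=O)OC/C=C/c1cc(OC)c(OC)c(OC)c1
F0 | step 5 | none | none
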